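The runs were generated by integration with made-up constants; scatter was added.

I draw one straight line. The flask asked about is the alpha run, followed so far to 10.0 h, and epsilon is its earlier twin with more free catalyst than alpha.

| flask | left-handed substrate | right-handed substrate | solid reagent | free catalyst | remark | time |
|---|---|---|---|---|---|---|
| alpha | 1 M | 1 M | 1.1 equiv | 0.2 mol% | the very flask that is asked about, followed so far |  |
| epsilon | 1 M | 1 M | 1.1 equiv | 0.4 mol% | run made earlier |  |
| flask | 1.0 M | 1.0 M | 1.10 equiv | 0.2 mol% |  | 30 h |

| run | time / h | left-handed substrate / % | right-handed substrate / % | left-handed product / % |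
|---|---|---|---|---|
| alpha | 0.667 | 50.0 | 50.0 | 0 |
| alpha | 2.00 | 49.6 | 50.5 | 0.1 |
| alpha | 3.00 | 48.6 | 49.8 | 0 |
| alpha | 5.00 | 49.5 | 49.8 | 0.9 |
| alpha | 6.00 | 48.2 | 50.2 | 1.2 |
| alpha | 10.0 | 48.0 | 51.0 | 2.1 |
| epsilon | 1.50 | 50.1 | 50.6 | 0.7 |
| epsilon | 3.00 | 49.8 | 50.5 | 0.3 |
| epsilon | 5.00 | 49.2 | 48.8 | 2.0 |
| epsilon | 8.00 | 47.9 | 49.5 | 1.3 |
| epsilon | 12.0 | 47.4 | 49.7 | 3.4 |
| epsilon | 20.0 | 45.1 | 50.4 | 5.2 |

(readings scatter by 0.5 percentage points)

- free catalyst is single-handed; left-handed substrate and right-handed substrate are mirror images of each other, charged as a racemate, each of them at the stated concentration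
- as a solid, counted per litre of solution: solid reagent
- the earlier runs were read with a standard deviation of 0.5 percentage points
- at the start none of the solid reagent is in solution
- an excess is the difference of the two amounts in percent of their sum
- an excess is below zero if the other one leads

- part of the left-handed substrate and right-handed substrate charged together that has reacted at 30 h
- excess of left-handed product over right-handed product in the product at 30 h
- excess of right-handed substrate over left-handed substrate among what is left of the two at 30 h

In alpha the left-handed product stands at 2.1 % at 10.0 h, a reading that carries the scatter of 0.5 percentage points. The bench rule for a small conversion is that a product rising steadily keeps its pace, a zero-order stretch. So I take the slope from that reading, 0.00420 M/h, and over 30 h my line gives 6.30 % reacted.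

The rule has a border: each unit of product on this line takes solid reagent from the charge. I call the charge of solid reagent divided by the slope the supply time, and here it is 262 h. The 30 h of this flask is shorter than that, just 11.5 % of it, so I keep the line.

The forecast holds that “rate stays roughly constant over this small conversion”, and it gives 6 % reacted, a little less than my line, with 95 % for the product excess and 6.1 % for the substrate excess.

The flask gives 7.64 % reacted, 97.6 % and 8.04 %, so the forecast holds on all three.

    free catalyst + left-handed substrate ⇌ catalyst intermediate A (K = 2.30 /M, k = 650 /M/h)
    free catalyst + right-handed substrate ⇌ catalyst intermediate B (K = 0.910 /M, k = 590 /M/h)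
    partner + catalyst intermediate A → free catalyst + left-handed product (k = 550 /M/h)
    partner + catalyst intermediate B → free catalyst + right-handed product (k = 15.0 /M/h)
    solid reagent ⇌ partner, rate k5*(cs5 - [partner]) while solid is left; crystals form when [partner] > cs5 (solubility = 0.0880 M, k = 0.0710 /h)
    2 free catalyst ⇌ resting dimer, settled at all times (K = 610 /M)
    free catalyst ⇌ dormant form (K = 0.710, k = 0.0680 /h)

This flask owes its product excess mainly to the reverse step, in which catalyst intermediate B returns to free catalyst and right-handed substrate. The run without that reverse step gives −82.7 % against 97.6 % here, so in that run the right-handed product leads.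

For the neighbour flask charged with 0.280 equiv of solid reagent, the supply time shrinks to 66.7 h, still longer than 30 h, so I expect the same line. That neighbour flask gives 7.64 % reacted, with 41.4 % of its solid reagent left.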